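(The readings were generated by integration with constants of no real substance; the scatter is artificial.)

If a flask loses its starting material in proportion to what is left, the fraction left is the exponential of minus a constant times the time.

- north-east: starting material 20 mM; partner 22 mM; protic impurity 10 mM; catalyst 20 µM; the very flask that is asked about, followed so far
- flask: starting material 20 mM; partner 22.0 mM; protic impurity 10.0 mM; catalyst 20 µM; time 1.5 h

north-east run (percent of the starting material charged)

| time / min | target / % | starting material / % |
|---|---|---|
| 2.00 | 0 | 98.1 |
| 6.00 | 0.4 | 95.2 |
| 10.0 | 1.6 | 91.2 |
| 15.0 | 2.9 | 85.9 |
| 20.0 | 1.7 | 81.9 |
| 30.0 | 3.7 | 73.5 |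
| 40.0 | 7.6 | 65.7 |

(standard deviation of a reading: 1 percentage point)

- the numbers in the tables scatter with a standard deviation of 1 percentage point

- amount of target in the flask at 1.5 h, in percent of the starting material charged
- amount of starting material in the flask at 1.5 h, in percent of the starting material charged
- amount of intermediate in the flask at 1.5 h, in percent of the starting material charged
- concentration of partner at 1.5 h, in mM

From the last reading of the north-east run I took the loss constant, the natural logarithm of the inverse fraction left divided by the time: 0.0105 min⁻¹, a reading with its scatter. Going round once more with the reading at 20.0 min gave 0.00998 min⁻¹, smaller than the later value, so I saw no slowing. I then put the constant back into the flask asked about, which is that run followed further, and at 1.5 h the fraction left came to 38.9%.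

The forecast gave 38% of starting material, a little less than my reckoning, with 38% of intermediate, 24% of target and 9.6 mM of partner. Its ground: “Starting material falls almost exponentially”.

The flask gave 39.2% of starting material, 39.7% of intermediate, 21.1% of target and 11.0 mM of partner.

    starting material + catalyst → catalyst + intermediate (k = 520 L mol⁻¹ min⁻¹)
    partner + catalyst + intermediate → catalyst + target (k = 31000 L² mol⁻² min⁻¹)
    partner + protic impurity → quenched reagent (k = 0.790 L mol⁻¹ min⁻¹)

In this flask the catalyst stood at 100% of its charge at 1.50 h, which is what a pseudo-first-order loss with one constant asks for. For the neighbour flask with 0.0050 mM of catalyst, I scaled the loss constant by the ratio of catalyst charges to 0.00263 min⁻¹, which put the fraction left at 79.0%. That neighbour flask held 79.1% of starting material at 1.50 h.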